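**Retrosynthetic overview**
- Manuifolin D ⇐ its 7,2'-bis-TIPS ether ⇐ the C2 lactol ⇐ the (3R)-3-arylchroman-2-one. The silyl groups and the extra oxidation level at C2 (C=O → CHOH → CH2) are removed after ring closure, without reopening the ring.
- (3R)-3-Arylchroman-2-one ⇐ ring-B arylacetic acid (C2–C3) + ring-A o-quinone methide (O1–C8a–C4a–C4, released from a 2-(sulfonylmethyl)phenol). A catalytic enantioselective formal [4+2] makes C3–C4 and O1–C2, closes the pyran ring and sets C3.
- Enabling feature: C4 is benzylic on ring A, ortho to O1 (on C8a) and para to the oxygen on C7, so O1–C8a–C4a–C4 can be unmasked as a donor-stabilised oxa-diene. C3 is benzylic on ring B, so C2–C3 can be delivered as an arylacetic acid enolate.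
- Ring-B acid ⇐ methyl 2,4-dihydroxyphenylacetate by 4'-O-prenylation, aromatic Claisen shift to C5' (gives the 1,1-dimethylallyl group) and a second O-prenylation. The ring-A sulfone ⇐ 2,4-dihydroxybenzaldehyde.
- Ring order: rings A and B are bought as benzene rings. The dihydropyran ring is the only ring formed and is closed last.

Key step: step 9

Remark: isoflavan numbering is used (O1, C2, C3, C4, C4a–C8a for the chroman, primed numbers for ring B). The stereocentre of the given SMILES is (3R). Methyl 2,4-dihydroxyphenylacetate, 2,4-dihydroxybenzaldehyde and both antipodes of HyperBTM are taken as commercial. TIPS = triisopropylsilyl, prenyl = 3-methylbut-2-enyl, 1,1-dimethylallyl = 2-methylbut-3-en-2-yl.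

**Step 1**
Reactants: 1 methyl 2-(2,4-dihydroxyphenyl)acetate
Product: 2 methyl 2-[2-hydroxy-4-(prenyloxy)phenyl]acetate
Conditions: prenyl bromide (1.0 equiv), K2CO3, acetone, rt
Reagents that add atoms: prenyl bromide, CC(C)=CCBr
Why: Williamson etherification, expected at the 4-OH because the 2-OH is flanked by the CH2CO2Me arm and hydrogen-bonded to its carbonyl, while one equivalent of halide limits bis-alkylation.

**Step 2**
Reactants: 2 methyl 2-[2-hydroxy-4-(prenyloxy)phenyl]acetate
Product: 3 methyl 2-[4-(prenyloxy)-2-(triisopropylsilyloxy)phenyl]acetate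
Conditions: TIPSCl, imidazole, DMF, rt
Reagents that add atoms: triisopropylsilyl chloride, CC(C)[Si](Cl)(C(C)C)C(C)C
Why: Standard phenol silylation; the bulky TIPS ether should survive heat, mild base, hydride and cold Lewis acid, shields C3' in step 3 and leaves with fluoride at the end.

**Step 3**
Reactants: 3 methyl 2-[4-(prenyloxy)-2-(triisopropylsilyloxy)phenyl]acetate
Product: 5 methyl 2-[4-hydroxy-5-(1,1-dimethylallyl)-2-(triisopropylsilyloxy)phenyl]acetate, via dienone 4 (not isolated)
Conditions: PhNEt2, 190 °C, sealed tube, short heating under Ar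
Reagents that add atoms: none
Why: Aromatic Claisen rearrangement ([3,3] with allyl inversion, then tautomerisation of 4) turns the O-prenyl group into the C-bound 1,1-dimethylallyl group; migration to C5' rather than C3' is expected because C3' is wedged between OTIPS and the ether oxygen and a meta donor directs away from itself, and the substituted para carbon C1' rules out a following Cope shift.

**Step 4**
Reactants: 5 methyl 2-[4-hydroxy-5-(1,1-dimethylallyl)-2-(triisopropylsilyloxy)phenyl]acetate
Product: 6 methyl 2-[5-(1,1-dimethylallyl)-4-(prenyloxy)-2-(triisopropylsilyloxy)phenyl]acetate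
Conditions: prenyl bromide, K2CO3, acetone, reflux
Reagents that add atoms: prenyl bromide, CC(C)=CCBr
Why: Williamson etherification of the only free phenol, which completes the substitution pattern of ring B.

**Step 5**
Reactants: 6 methyl 2-[5-(1,1-dimethylallyl)-4-(prenyloxy)-2-(triisopropylsilyloxy)phenyl]acetate
Product: 7 2-[5-(1,1-dimethylallyl)-4-(prenyloxy)-2-(triisopropylsilyloxy)phenyl]acetic acid
Conditions: LiOH·H2O, THF/H2O, 0 °C → rt; then 1 M HCl to pH 4
Reagents that add atoms: lithium hydroxide, [Li+].[OH-]
Why: Saponification of an unhindered methyl ester, which should be much faster than attack of hydroxide on the ortho-flanked aryl TIPS ether.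

**Step 6**
Reactants: 8 2,4-dihydroxybenzaldehyde
Product: 9 2-hydroxy-4-(triisopropylsilyloxy)benzaldehyde
Conditions: TIPSCl (1.05 equiv), imidazole, CH2Cl2, 0 °C
Reagents that add atoms: triisopropylsilyl chloride, CC(C)[Si](Cl)(C(C)C)C(C)C
Why: Selective silylation of the 4-OH, because the 2-OH is tied up in a strong hydrogen bond to the aldehyde oxygen.

**Step 7**
Reactants: 9 2-hydroxy-4-(triisopropylsilyloxy)benzaldehyde
Product: 10 2-(hydroxymethyl)-5-(triisopropylsilyloxy)phenol
Conditions: NaBH4, THF/MeOH, 0 °C
Reagents that add atoms: none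
Why: Borohydride reduction of an aromatic aldehyde, to which the silyl ether and the phenol are inert at 0 °C.

**Step 8**
Reactants: 10 2-(hydroxymethyl)-5-(triisopropylsilyloxy)phenol
Product: 11 2-[(4-methylphenyl)sulfonylmethyl]-5-(triisopropylsilyloxy)phenol
Conditions: p-TolSO2H (1.5 equiv, freshly liberated from its sodium salt), CH2Cl2, rt
Reagents that add atoms: p-toluenesulfinic acid, Cc1ccc(cc1)S(=O)O
Why: Acid-promoted SN1-type substitution of a benzylic alcohol activated by an ortho and a para oxygen, in which the sulfinate binds through sulfur to give a stable, storable sulfone.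

**Step 9**
Reactants: 7 2-[5-(1,1-dimethylallyl)-4-(prenyloxy)-2-(triisopropylsilyloxy)phenyl]acetic acid; 11 2-[(4-methylphenyl)sulfonylmethyl]-5-(triisopropylsilyloxy)phenol
Product: 15 (3R)-3-[5-(1,1-dimethylallyl)-4-(prenyloxy)-2-(triisopropylsilyloxy)phenyl]-7-(triisopropylsilyloxy)chroman-2-one, via mixed anhydride 12 (not isolated), via o-quinone methide 13 (not isolated), via ammonium enolate 14 (not isolated)
Conditions: 7, PivCl, iPr2NEt, CH2Cl2, 0 °C; then (2S,3R)-HyperBTM (10 mol %), 11 (1.5 equiv), Cs2CO3, 0 °C
Reagents that add atoms: none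
Why: Isothiourea (Lewis base) catalysed Michael addition–lactonisation, a stepwise formal [4+2] between a C(1)-ammonium enolate and an o-quinone methide made in situ; the closest known reactions are the isothiourea-catalysed annulations of arylacetic acids with enone-type acceptors and the carbene-enolate/o-quinone methide annulation to 3-substituted dihydrocoumarins. Mixed anhydride 12 N-acylates the catalyst and deprotonation gives the (Z)-enolate 14, held planar by a 1,5-O···S contact, while Cs2CO3 deprotonates 11 and the phenoxide expels sulfinate to give 13. C3 of 14 adds to the exocyclic CH2 of 13 (the future C4), driven by re-aromatisation of ring A, and the phenoxide O1 so released attacks the acyl ammonium carbonyl C2 in a 6-exo-trig acyl substitution that closes the ring and frees the catalyst. C3, the only new stereocentre, is set in the C3–C4 bond formation by the catalyst: the pseudo-axial C2-phenyl group of (2S,3R)-HyperBTM covers one face of 14, and attack anti to it corresponds to (3R). The step needs C-alkylation of the enolate rather than O-acylation of the phenoxide of 11, cross-reaction rather than self-condensation of 13, and no enolisation of 15; the para OTIPS group of ring A speeds sulfinate loss and tempers 13, reversible sulfinate re-addition keeps 13 at low concentration, 13 offers a single electrophilic carbon, and the low temperature with a heterogeneous base protects the acidic C3–H. The alkenes, the aryl prenyl ether and both silyl ethers are inert to these mild, non-acidic conditions.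

**Step 10**
Reactants: 15 (3R)-3-aryl-7-(triisopropylsilyloxy)chroman-2-one
Product: 16 (3R)-3-[5-(1,1-dimethylallyl)-4-(prenyloxy)-2-(triisopropylsilyloxy)phenyl]-7-(triisopropylsilyloxy)chroman-2-ol (mixture of C2 epimers, used crude)
Conditions: DIBAL-H (1.1 equiv), CH2Cl2, −78 °C; Rochelle salt work-up
Reagents that add atoms: none
Why: Partial reduction of a lactone to the lactol through an aluminium hemiacetal that is stable at −78 °C, so the ring stays closed; the non-basic reagent should leave C3 untouched, and the C2 configuration is irrelevant because C2 becomes CH2.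

**Step 11**
Reactants: 16 (3R)-3-aryl-7-(triisopropylsilyloxy)chroman-2-ol
Product: 17 (3R)-3-[5-(1,1-dimethylallyl)-4-(prenyloxy)-2-(triisopropylsilyloxy)phenyl]-7-(triisopropylsilyloxy)chroman
Conditions: Et3SiH (5 equiv), BF3·OEt2, CH2Cl2, −78 °C
Reagents that add atoms: none
Why: Ionic hydrogenation of a lactol (Lewis acid ionisation at C2, then hydride transfer from the silane); a large excess of silane at −78 °C should capture the cation faster than it can lose H3 or than the Lewis acid can attack the prenyl ether, so C3 is retained.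

**Step 12**
Reactants: 17 (3R)-7,2'-bis-O-TIPS manuifolin D
Product: 18 manuifolin D, (3R)-3-[2-hydroxy-5-(1,1-dimethylallyl)-4-(prenyloxy)phenyl]chroman-7-ol
Conditions: TBAF, AcOH, THF, 0 °C
Reagents that add atoms: none
Why: Fluoride desilylation of both aryl silyl ethers under buffered conditions, which touch neither the acid-sensitive prenyl ether, nor the alkenes, nor the now non-acidic C3–H.

**Compound list**
1 | methyl 2-(2,4-dihydroxyphenyl)acetate | COC(=O)Cc1ccc(O)cc1O | starting material
2 | methyl 2-[2-hydroxy-4-(prenyloxy)phenyl]acetate | COC(=O)Cc1ccc(OCC=C(C)C)cc1O | intermediate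
3 | methyl 2-[4-(prenyloxy)-2-(triisopropylsilyloxy)phenyl]acetate | COC(=O)Cc1ccc(OCC=C(C)C)cc1O[Si](C(C)C)(C(C)C)C(C)C | intermediate
4 | Claisen dienone, the racemic 6-(1,1-dimethylallyl)cyclohexa-2,4-dienone tautomer of 5 | COC(=O)CC1=CC(C(C)(C)C=C)C(=O)C=C1O[Si](C(C)C)(C(C)C)C(C)C | intermediate
5 | methyl 2-[4-hydroxy-5-(1,1-dimethylallyl)-2-(triisopropylsilyloxy)phenyl]acetate | COC(=O)Cc1cc(C(C)(C)C=C)c(O)cc1O[Si](C(C)C)(C(C)C)C(C)C | intermediate
6 | methyl 2-[5-(1,1-dimethylallyl)-4-(prenyloxy)-2-(triisopropylsilyloxy)phenyl]acetate | COC(=O)Cc1cc(C(C)(C)C=C)c(OCC=C(C)C)cc1O[Si](C(C)C)(C(C)C)C(C)C | intermediate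
7 | 2-[5-(1,1-dimethylallyl)-4-(prenyloxy)-2-(triisopropylsilyloxy)phenyl]acetic acid | OC(=O)Cc1cc(C(C)(C)C=C)c(OCC=C(C)C)cc1O[Si](C(C)C)(C(C)C)C(C)C | intermediate
8 | 2,4-dihydroxybenzaldehyde | O=Cc1ccc(O)cc1O | starting material
9 | 2-hydroxy-4-(triisopropylsilyloxy)benzaldehyde | O=Cc1ccc(O[Si](C(C)C)(C(C)C)C(C)C)cc1O | intermediate
10 | 2-(hydroxymethyl)-5-(triisopropylsilyloxy)phenol | OCc1ccc(O[Si](C(C)C)(C(C)C)C(C)C)cc1O | intermediate
11 | 2-[(4-methylphenyl)sulfonylmethyl]-5-(triisopropylsilyloxy)phenol | Cc1ccc(cc1)S(=O)(=O)Cc1ccc(O[Si](C(C)C)(C(C)C)C(C)C)cc1O | intermediate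
12 | mixed anhydride of 7 with pivalic acid | CC(C)(C)C(=O)OC(=O)Cc1cc(C(C)(C)C=C)c(OCC=C(C)C)cc1O[Si](C(C)C)(C(C)C)C(C)C | intermediate
13 | 6-methylidene-3-(triisopropylsilyloxy)cyclohexa-2,4-dien-1-one (o-quinone methide) | C=C1C=CC(O[Si](C(C)C)(C(C)C)C(C)C)=CC1=O | intermediate
14 | (Z)-C(1)-ammonium enolate of 7 bound to (2S,3R)-HyperBTM | [O-]/C(=C\c1cc(C(C)(C)C=C)c(OCC=C(C)C)cc1O[Si](C(C)C)(C(C)C)C(C)C)[N+]1=C2Sc3ccccc3N2C[C@@H](C(C)C)[C@H]1c1ccccc1 | intermediate
15 | (3R)-3-[5-(1,1-dimethylallyl)-4-(prenyloxy)-2-(triisopropylsilyloxy)phenyl]-7-(triisopropylsilyloxy)chroman-2-one | C=CC(C)(C)c1cc([C@@H]2C(=O)Oc3cc(O[Si](C(C)C)(C(C)C)C(C)C)ccc3C2)c(O[Si](C(C)C)(C(C)C)C(C)C)cc1OCC=C(C)C | intermediate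
16 | (3R)-3-[5-(1,1-dimethylallyl)-4-(prenyloxy)-2-(triisopropylsilyloxy)phenyl]-7-(triisopropylsilyloxy)chroman-2-ol, C2 epimers | C=CC(C)(C)c1cc([C@@H]2C(O)Oc3cc(O[Si](C(C)C)(C(C)C)C(C)C)ccc3C2)c(O[Si](C(C)C)(C(C)C)C(C)C)cc1OCC=C(C)C | intermediate
17 | (3R)-3-[5-(1,1-dimethylallyl)-4-(prenyloxy)-2-(triisopropylsilyloxy)phenyl]-7-(triisopropylsilyloxy)chroman | C=CC(C)(C)c1cc([C@@H]2COc3cc(O[Si](C(C)C)(C(C)C)C(C)C)ccc3C2)c(O[Si](C(C)C)(C(C)C)C(C)C)cc1OCC=C(C)C | intermediate
18 | manuifolin D, (3R)-3-[2-hydroxy-5-(1,1-dimethylallyl)-4-(prenyloxy)phenyl]chroman-7-ol | C=CC(C)(C)c1cc([C@@H]2COc3cc(O)ccc3C2)c(O)cc1OCC=C(C)C | target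

**Total step count:** 12. **Longest linear sequence:** 9 steps (steps 1–5 and 9–12).

**Steps most likely to fail**

1. **Step 9.**
   - What may go wrong: O-acylation of the phenoxide of 11 by 12 or by the acylated catalyst, self-condensation of 13, slow turnover caused by the bulky ortho OTIPS group, and base-mediated enolisation of the α-aryl lactone that would erode enantiopurity. If the sense of induction were opposite to the model, the (2R,3S) catalyst would be used.
   - Fallback, from 7 and 11, back to the route at 15: acid 7 would be doubly deprotonated with n-BuLi in THF in the presence of a recoverable C2-symmetric chiral tetraamine. The amine serves as its dilithium amide, a non-covalent auxiliary, in the antipode that exposes the same enolate face.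
   - The lithium phenoxide of 11 would be added at −78 °C and the mixture warmed, so that 13 is released in the presence of the chiral enediolate aggregate.
   - Conjugate addition and mild acidic work-up should give (2R)-2-[5-(1,1-dimethylallyl)-4-(prenyloxy)-2-(triisopropylsilyloxy)phenyl]-3-[2-hydroxy-4-(triisopropylsilyloxy)phenyl]propanoic acid F1. Its carboxylate form has no acidic α-hydrogen and cannot racemise in the basic medium.
   - Neutral dehydrative lactonisation (EDC·HCl, CH2Cl2, 0 °C) closes the same ring to give 15.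

2. **Step 11.**
   - What may go wrong: ionisation of the aryl prenyl ether by the Lewis acid, participation of the 2'-silyloxy oxygen at the cationic C2, and loss and return of H3 (enol ether formation and reprotonation) that would racemise C3.
   - Fallback, from 16, back at 17, ring kept closed and no acid used: the lactol would be converted with PhSSPh and PBu3 (CH2Cl2, rt) into the O,S-acetal (3R)-3-aryl-2-(phenylsulfanyl)-7-(triisopropylsilyloxy)chroman F2.
   - F2 would then be reduced by a radical chain (Bu3SnH, AIBN, toluene, 80 °C). The α-oxy radical at C2 abstracts hydrogen far faster than it could rearrange, and C3 is never involved, so 17 results.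

3. **Step 3.**
   - What may go wrong: partial migration to C3', abnormal Claisen isomerisation of the 1,1-dimethylallyl group, and thermal cyclisation of the o-allylphenol to a dihydrobenzofuran.
   - Fallback, from 1, back at 6, replacing steps 1–4 by a cross-coupling logic: bromination (NBS, MeCN, −10 °C) para to the 2-OH should give methyl 2-(5-bromo-2,4-dihydroxyphenyl)acetate F3.
   - The 4-OH, now the more acidic one because it is ortho to bromine, would be prenylated (prenyl bromide, K2CO3, acetone) to give methyl 2-[5-bromo-2-hydroxy-4-(prenyloxy)phenyl]acetate F4.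
   - F4 would be silylated (TIPSCl, imidazole, DMF) to give methyl 2-[5-bromo-4-(prenyloxy)-2-(triisopropylsilyloxy)phenyl]acetate F5.
   - A γ-selective Suzuki–Miyaura allyl–aryl coupling with prenylboronic acid pinacol ester (Pd, bulky biaryl phosphine tuned for γ-attack, K3PO4, THF/H2O, 40 °C) then installs the 1,1-dimethylallyl group at the brominated carbon, with fixed regiochemistry, and gives 6.

**Further compounds**
F1 | step 9 | (2R)-2-[5-(1,1-dimethylallyl)-4-(prenyloxy)-2-(triisopropylsilyloxy)phenyl]-3-[2-hydroxy-4-(triisopropylsilyloxy)phenyl]propanoic acid | C=CC(C)(C)c1cc([C@H](C(=O)O)Cc2ccc(O[Si](C(C)C)(C(C)C)C(C)C)cc2O)c(O[Si](C(C)C)(C(C)C)C(C)C)cc1OCC=C(C)C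
F2 | step 11 | (3R)-3-[5-(1,1-dimethylallyl)-4-(prenyloxy)-2-(triisopropylsilyloxy)phenyl]-2-(phenylsulfanyl)-7-(triisopropylsilyloxy)chroman, C2 epimers | C=CC(C)(C)c1cc([C@@H]2C(Sc3ccccc3)Oc3cc(O[Si](C(C)C)(C(C)C)C(C)C)ccc3C2)c(O[Si](C(C)C)(C(C)C)C(C)C)cc1OCC=C(C)C
F3 | step 3 | methyl 2-(5-bromo-2,4-dihydroxyphenyl)acetate | COC(=O)Cc1cc(Br)c(O)cc1O
F4 | step 3 | methyl 2-[5-bromo-2-hydroxy-4-(prenyloxy)phenyl]acetate | COC(=O)Cc1cc(Br)c(OCC=C(C)C)cc1O
F5 | step 3 | methyl 2-[5-bromo-4-(prenyloxy)-2-(triisopropylsilyloxy)phenyl]acetate | COC(=O)Cc1cc(Br)c(OCC=C(C)C)cc1O[Si](C(C)C)(C(C)C)C(C)C
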